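**Plan**
Retrosynthetic cuts: (a) the C15–O bond of the peroxy-lactol, back to the 11-hydroperoxy-(12E)-15,16-dial; (b) C12=C13, back to a C11-peroxy C12 aldehyde and a formyl ylide that carries C13–C16; (c) the C11–O bond, back to the silyl enol ether of the C12 aldehyde and O2; (d) C12, then 7α-OH/8(17)-ene back to the 7,8-alkene of drimenol, and C11 back to a C9 ketone; (e) ring A at C1–C10 and C3–C4, leaving 6-methylcarvone and a three-carbon unit; (f) C10–CH3.
Forward order: ring B is (R)-carvone; methylation, then an alkylative (3+3) annulation builds ring A; C11 is added at the C9 ketone; the 7,8-alkene becomes 7α-OH/8(17)-ene; C12 is added by homologation; C11 is oxygenated with singlet oxygen; a Wittig reaction adds C13–C16; the seven-membered peroxide ring closes last, on deprotection.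
Enabling feature: in ring A (C1–C5 and C10) the two quaternary carbons C4 (gem-dimethyl) and C10 (angular methyl) both sit on C5–H, and C1–C3 are plain CH2. C4 and C10 therefore map onto the isopropenyl carbon and the α′-carbon of carvone, and the isopropenyl CH2 ends as a methyl group on C4.
Stereochemistry: C5 from (R)-carvone; C10 by alkylation anti to the isopropenyl group; C9 by α-face hydroboration; C7 by α-face epoxidation; C11 by the face of singlet-oxygen attack on the silyl enol ether; the 12E geometry, which puts C14 cis to C11, by the stabilised ylide; the lactol carbon C15 is thermodynamic.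
Key step: step 4

Remark: positions follow labdane numbering (ring A = C1–C5 with C10, ring B = C5–C10, C17 = exocyclic methylene carbon). The lactol carbon C15 is a hemiperoxyacetal and is assumed to equilibrate to the drawn epimer (OH trans to the C11 substituent).

**Step 1**
Reactants: 1 ethyl (2Z)-3-iodoprop-2-enoate
Product: 2 (2Z)-3-iodoprop-2-en-1-ol
Conditions: i-Bu2AlH (2.2 equiv), CH2Cl2, −78 °C
Reagents that add atoms: none
Why: Aluminium hydride reduction of the ester to the primary allylic alcohol at low temperature should leave the vinyl iodide and its Z geometry untouched.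

**Step 2**
Reactants: 2 (2Z)-3-iodoprop-2-en-1-ol
Product: 3 (1Z)-3-bromo-1-iodoprop-1-ene
Conditions: CBr4, PPh3, CH2Cl2, 0 °C
Reagents that add atoms: carbon tetrabromide, BrC(Br)(Br)Br
Why: The Appel reaction replaces the primary allylic OH by bromide under neutral conditions (SN2 at CH2) without changing the Z-alkene.

**Step 3**
Reactants: 4 (R)-(−)-carvone
Product: 5 (5R,6S)-6-methylcarvone
Conditions: LiN(iPr)2, THF, −78 °C; MeI, −78 → 0 °C
Reagents that add atoms: iodomethane, CI
Why: Kinetic α′-deprotonation gives the cross-conjugated lithium dienolate, which is C-methylated (enolate alkylation); the new C6 centre (mainly trans to isopropenyl) is erased by enolization in step 4, so both epimers can be used.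

**Step 4**
Reactants: 5 (5R,6S)-6-methylcarvone; 3 (1Z)-3-bromo-1-iodoprop-1-ene
Product: 7 (4aS,8aS)-2,5,5,8a-tetramethyl-4a,5,8,8a-tetrahydronaphthalen-1(4H)-one, via iodoallyl ketone 6 (not isolated)
Conditions: LiN(iPr)2, THF–DMPU, −78 °C; 3, −78 → 0 °C; then Pd(OAc)2 (cat.), PPh3, HCO2Na, Et4NCl, DMF, 80 °C, same flask
Reagents that add atoms: none
Why: LiN(iPr)2 removes the only α′-hydrogen of 5 and the tetrasubstituted enolate carbon is alkylated by the allylic bromide of 3 in an SN2 step (bond C1–C10); zerovalent palladium then inserts into the retained Z-vinyl iodide of 6 and the vinylpalladium adds across the isopropenyl group in a 6-exo-trig syn-carbopalladation that closes ring A (bond C3–C4) and makes C4 quaternary. The resulting neopentyl-type alkylpalladium has no β-hydrogen and is reduced by formate (decarboxylation, then C–H reductive elimination), so the former isopropenyl CH2 becomes the second methyl group on C4. The closest known reaction types are the trans-selective second α′-alkylation of 6-alkylcarvones and the intramolecular reductive Heck cyclization onto 1,1-disubstituted alkenes. The only new stereocentre, C10, is set in the alkylation by the C5 centre of carvone: the electrophile should enter anti to the pseudo-axial isopropenyl group, which puts the C1 chain trans to C4 on ring B and hence gives the trans ring fusion on closure. The step needs C- over O-alkylation (lithium enolate, soft allylic bromide), insertion faster than hydride capture of the vinylpalladium (intramolecular 6-exo insertion precedes formate decarboxylation) and 6-exo over 7-endo insertion (the usual preference); the Z geometry of 3 places palladium cis to C1 so that the ring alkene can form.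

**Step 5**
Reactants: 7 (4aS,8aS)-2,5,5,8a-tetramethyl-4a,5,8,8a-tetrahydronaphthalen-1(4H)-one
Product: 8 (4aS,8aS)-2,5,5,8a-tetramethyl-4a,5,6,7,8,8a-hexahydronaphthalen-1(4H)-one
Conditions: H2 (1 atm), RhCl(PPh3)3 (cat.), benzene–EtOH, rt
Reagents that add atoms: none
Why: Homogeneous hydrogenation with RhCl(PPh3)3 should reduce the unconjugated cis-disubstituted C2=C3 alkene of ring A and leave the trisubstituted conjugated C7=C8 alkene; no stereocentre is formed.

**Step 6**
Reactants: 8 (4aS,8aS)-2,5,5,8a-tetramethyl-4a,5,6,7,8,8a-hexahydronaphthalen-1(4H)-one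
Product: 9 (4aS,8aS)-2,5,5,8a-tetramethyl-1-methylidene-1,4,4a,5,6,7,8,8a-octahydronaphthalene
Conditions: Ph3PCH3Br, KOt-Bu, toluene, 90 °C
Reagents that add atoms: methyltriphenylphosphonium bromide, C[P+](c1ccccc1)(c1ccccc1)c1ccccc1.[Br-]
Why: Wittig methylenation under forcing conditions suits this hindered ketone, which has no α′-hydrogen (C10 is quaternary) and no epimerizable centre.

**Step 7**
Reactants: 9 (4aS,8aS)-2,5,5,8a-tetramethyl-1-methylidene-1,4,4a,5,6,7,8,8a-octahydronaphthalene
Product: 11 (−)-drimenol, via alkylborane 10 (not isolated)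
Conditions: 9-BBN, THF, 0 °C → reflux; then NaOH, H2O2, 0 °C → rt
Reagents that add atoms: 9-borabicyclo[3.3.1]nonane, B1C2CCCC1CCC2 (its atoms stay only in 10); hydrogen peroxide, OO
Why: Hydroboration–oxidation: the bulky borane should add boron to the terminal carbon C11 of the semicyclic diene and deliver hydrogen to C9 from the α-face, opposite the axial C10 methyl group, which sets C9 (9α-H, 9β-CH2OH); the C–B bond is oxidised with retention.

**Step 8**
Reactants: 11 (−)-drimenol
Product: 12 (−)-drimenol 7α,8α-epoxide
Conditions: mCPBA, NaHCO3, CH2Cl2, 0 °C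
Reagents that add atoms: 3-chloroperoxybenzoic acid, O=C(OO)c1cccc(Cl)c1
Why: Prilezhaev epoxidation of the only alkene should occur on the α-face, anti to the axial angular methyl group, which fixes the C7–O bond as 7α.

**Step 9**
Reactants: 12 (−)-drimenol 7α,8α-epoxide
Product: 13 7α-hydroxyalbicanol
Conditions: Et2AlCl, lithium 2,2,6,6-tetramethylpiperidide, toluene, 0 °C → rt (excess; the C11–OH is carried as its aluminium alkoxide)
Reagents that add atoms: none
Why: Aluminium amide-mediated epoxide-to-allylic-alcohol isomerization: the amide removes a proton from the C8 methyl group (the least hindered β-hydrogen) in a syn cyclic transition state while the tertiary C8–O bond breaks, so the 8(17)-alkene forms and the 7α-oxygen keeps its configuration.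

**Step 10**
Reactants: 13 7α-hydroxyalbicanol
Product: 14 7α-hydroxyalbicanal
Conditions: TEMPO (cat.), PhI(OAc)2, CH2Cl2, rt
Reagents that add atoms: none
Why: Oxoammonium (TEMPO) oxidation should select the unhindered primary C11 alcohol over the axial secondary allylic 7α-OH and is mild enough not to move the exocyclic alkene into conjugation.

**Step 11**
Reactants: 14 7α-hydroxyalbicanal
Product: 16 7α-hydroxy-13,14,15,16-tetranorlabd-8(17)-en-12-al, via methyl enol ether 15 (not isolated)
Conditions: Ph3PCH2OMe Cl, KOt-Bu (excess), THF, 0 °C; 14, −78 → 0 °C; then 1 M aq. HCl, THF, 0 °C → rt, same flask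
Reagents that add atoms: (methoxymethyl)triphenylphosphonium chloride, COC[P+](c1ccccc1)(c1ccccc1)c1ccccc1.[Cl-]; water, O
Why: Wittig methoxymethylenation at low temperature should outrun deprotonation at C9, and mild acid hydrolysis of the enol ether 15 gives the one-carbon-homologated aldehyde, in which C9 is no longer α to a carbonyl group.

**Step 12**
Reactants: 16 7α-hydroxy-13,14,15,16-tetranorlabd-8(17)-en-12-al
Product: 17 7α,12-bis(trimethylsilyloxy)-13,14,15,16-tetranorlabda-8(17),11-diene
Conditions: TMSOTf, Et3N (excess, added first), CH2Cl2, 0 °C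
Reagents that add atoms: trimethylsilyl trifluoromethanesulfonate, C[Si](C)(C)OS(=O)(=O)C(F)(F)F
Why: Soft enolization of the aldehyde with silyl triflate and amine gives the silyl enol ether (mainly 11Z expected; either geometry can be used) and silylates the 7α-OH at the same time; no stereocentre is touched.

**Step 13**
Reactants: 18 [2-(1,3-dioxolan-2-yl)ethyl]triphenylphosphonium bromide
Product: 19 3-(1,3-dioxolan-2-yl)-2-(triphenylphosphoranylidene)propanal
Conditions: KOt-Bu (2.2 equiv), THF, 0 °C; HCO2Et, 0 °C → rt
Reagents that add atoms: ethyl formate, CCOC=O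
Why: Deprotonation gives the non-stabilised ylide, which is C-formylated by ethyl formate (acylation of a phosphorus ylide); the excess base converts the acylphosphonium salt into the formyl-stabilised ylide.

**Step 14**
Reactants: 17 7α,12-bis(trimethylsilyloxy)-13,14,15,16-tetranorlabda-8(17),11-diene; 19 3-(1,3-dioxolan-2-yl)-2-(triphenylphosphoranylidene)propanal
Product: 21 (11S,12E)-15,15-(ethylenedioxy)-7α-(trimethylsilyloxy)-11-(trimethylsilylperoxy)labda-8(17),12-dien-16-al, via α-silylperoxy aldehyde 20 (not isolated)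
Conditions: O2, tetraphenylporphyrin (cat.), visible light, CH2Cl2, −78 °C; argon purge; then 19, −78 °C → rt, dark, same flask
Reagents that add atoms: dioxygen, O=O
Why: Singlet oxygen should react with the electron-rich silyl enol ether, and not with the 1,1-disubstituted 8(17)-alkene, in an ene-type addition with silyl migration (photooxygenation of silyl enol ethers to α-silylperoxy carbonyl compounds), entering at C11 from the face anti to quaternary C10 in the conformer that holds H9 in the plane of the double bond (allylic 1,3-strain; H9 is then not placed for abstraction), which sets the C11–O bond as in the target; the Wittig reaction of the α-peroxy aldehyde 20 with the formyl-stabilised ylide 19 should then give the 12E enal, with C11 trans to the formyl group and cis to C14.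

**Step 15**
Reactants: 21 (11S,12E)-15,15-(ethylenedioxy)-7α-(trimethylsilyloxy)-11-(trimethylsilylperoxy)labda-8(17),12-dien-16-al
Product: 23 (3S,7S)-3-hydroxy-7-[(1R,3R,4aS,8aS)-3-hydroxy-5,5,8a-trimethyl-2-methylidenedecahydronaphthalen-1-yl]-4,7-dihydro-3H-1,2-dioxepine-5-carbaldehyde, via 11-hydroperoxy dialdehyde 22 (not isolated)
Conditions: 1 M aq. HCl, THF, 0 °C → rt
Reagents that add atoms: water, O
Why: Aqueous acid should cleave the silyl ether, the silyl peroxide and the dioxolane; in 22 the 12E geometry holds C14–C15 cis to C11, so the 11-hydroperoxide adds to the C15 aldehyde (ring–chain tautomerism) to close the seven-membered peroxy-lactol, the enal stays conjugated, and C15 can equilibrate through 22 to the epimer drawn.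

**Compound list**
1 | ethyl (2Z)-3-iodoprop-2-enoate | CCOC(=O)/C=C\I | starting material
2 | (2Z)-3-iodoprop-2-en-1-ol | OC/C=C\I | intermediate
3 | (1Z)-3-bromo-1-iodoprop-1-ene | BrC/C=C\I | intermediate
4 | (R)-(−)-carvone, (5R)-2-methyl-5-(prop-1-en-2-yl)cyclohex-2-en-1-one | CC(=C)[C@@H]1CC=C(C)C(=O)C1 | starting material
5 | (5R,6S)-6-methylcarvone, (5R,6S)-2,6-dimethyl-5-(prop-1-en-2-yl)cyclohex-2-en-1-one (trans epimer drawn; the C6 epimer is equally usable) | CC1=CC[C@@H](C(C)=C)[C@H](C)C1=O | intermediate
6 | (5S,6S)-6-[(2Z)-3-iodoprop-2-en-1-yl]-2,6-dimethyl-5-(prop-1-en-2-yl)cyclohex-2-en-1-one (not isolated) | CC1=CC[C@@H](C(C)=C)[C@](C)(C/C=C\I)C1=O | intermediate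
7 | (4aS,8aS)-2,5,5,8a-tetramethyl-4a,5,8,8a-tetrahydronaphthalen-1(4H)-one | CC1=CC[C@H]2C(C)(C)C=CC[C@]2(C)C1=O | intermediate
8 | (4aS,8aS)-2,5,5,8a-tetramethyl-4a,5,6,7,8,8a-hexahydronaphthalen-1(4H)-one | CC1=CC[C@H]2C(C)(C)CCC[C@]2(C)C1=O | intermediate
9 | (4aS,8aS)-2,5,5,8a-tetramethyl-1-methylidene-1,4,4a,5,6,7,8,8a-octahydronaphthalene | CC1=CC[C@H]2C(C)(C)CCC[C@]2(C)C1=C | intermediate
10 | 9-{[(1S,4aS,8aR)-2,5,5,8a-tetramethyl-1,4,4a,5,6,7,8,8a-octahydronaphthalen-1-yl]methyl}-9-borabicyclo[3.3.1]nonane (not isolated) | CC1=CC[C@H]2C(C)(C)CCC[C@]2(C)[C@H]1CB1C2CCCC1CCC2 | intermediate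
11 | (−)-drimenol, [(1S,4aS,8aS)-2,5,5,8a-tetramethyl-1,4,4a,5,6,7,8,8a-octahydronaphthalen-1-yl]methanol | CC1=CC[C@H]2C(C)(C)CCC[C@]2(C)[C@H]1CO | intermediate
12 | (−)-drimenol 7α,8α-epoxide (oxirane across C7–C8 on the face opposite the angular methyl) | C[C@@]12O[C@@H]1C[C@H]1C(C)(C)CCC[C@]1(C)[C@H]2CO | intermediate
13 | 7α-hydroxyalbicanol (exocyclic methylene on C8, axial 7α-OH, CH2OH on C9) | C=C1[C@H](O)C[C@H]2C(C)(C)CCC[C@]2(C)[C@H]1CO | intermediate
14 | 7α-hydroxyalbicanal (C11 aldehyde of 13) | C=C1[C@H](O)C[C@H]2C(C)(C)CCC[C@]2(C)[C@H]1C=O | intermediate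
15 | 12-methoxy-13,14,15,16-tetranorlabda-8(17),11-dien-7α-ol, methyl enol ether C9–CH=CH–OMe (E/Z mixture, not isolated) | C=C1[C@H](O)C[C@H]2C(C)(C)CCC[C@]2(C)[C@H]1C=COC | intermediate
16 | 7α-hydroxy-13,14,15,16-tetranorlabd-8(17)-en-12-al (C9–CH2–CHO) | C=C1[C@H](O)C[C@H]2C(C)(C)CCC[C@]2(C)[C@H]1CC=O | intermediate
17 | 7α,12-bis(trimethylsilyloxy)-13,14,15,16-tetranorlabda-8(17),11-diene (11Z isomer drawn) | C=C1[C@H](O[Si](C)(C)C)C[C@H]2C(C)(C)CCC[C@]2(C)[C@H]1/C=C\O[Si](C)(C)C | intermediate
18 | [2-(1,3-dioxolan-2-yl)ethyl]triphenylphosphonium bromide | [Br-].c1ccc(cc1)[P+](CCC1OCCO1)(c1ccccc1)c1ccccc1 | starting material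
19 | 3-(1,3-dioxolan-2-yl)-2-(triphenylphosphoranylidene)propanal | O=CC(CC1OCCO1)=P(c1ccccc1)(c1ccccc1)c1ccccc1 | intermediate
20 | 7α-(trimethylsilyloxy)-11-(trimethylsilylperoxy)-13,14,15,16-tetranorlabd-8(17)-en-12-al (C11–O bond as in the target; 11R by the CIP rules because C12 is a formyl group here; not isolated) | C=C1[C@H](O[Si](C)(C)C)C[C@H]2C(C)(C)CCC[C@]2(C)[C@H]1[C@@H](OO[Si](C)(C)C)C=O | intermediate
21 | (11S,12E)-15,15-(ethylenedioxy)-7α-(trimethylsilyloxy)-11-(trimethylsilylperoxy)labda-8(17),12-dien-16-al | C=C1[C@H](O[Si](C)(C)C)C[C@H]2C(C)(C)CCC[C@]2(C)[C@H]1[C@@H](OO[Si](C)(C)C)/C=C(/C=O)CC1OCCO1 | intermediate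
22 | (11S,12E)-11-hydroperoxy-7α-hydroxylabda-8(17),12-diene-15,16-dial (not isolated) | C=C1[C@H](O)C[C@H]2C(C)(C)CCC[C@]2(C)[C@H]1[C@@H](OO)/C=C(/C=O)CC=O | intermediate
23 | (3S,7S)-3-hydroxy-7-[(1R,3R,4aS,8aS)-3-hydroxy-5,5,8a-trimethyl-2-methylidenedecahydronaphthalen-1-yl]-4,7-dihydro-3H-1,2-dioxepine-5-carbaldehyde | C=C1[C@H](O)C[C@H]2C(C)(C)CCC[C@]2(C)[C@H]1[C@@H]1C=C(C=O)C[C@@H](O)OO1 | target

**Step count**
Total steps: 15. Longest linear sequence: 13 (steps 1, 2, 4–12, 14 and 15, from ethyl (2Z)-3-iodoprop-2-enoate).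

**Steps most likely to fail**

Step 14. Singlet oxygen may add to the enol ether in the [2+2] sense, which cleaves C11–C12, or may abstract an allylic hydrogen instead of taking the silyl group. The facial selectivity at C11 may be poor. The α-silylperoxy aldehyde may fragment with loss of silanol before the sluggish α-substituted formyl ylide has reacted. The fallback replaces the ene reaction by a substitution, sets out from 16 and comes back to the route at 23. A Wittig reaction of 16 with 19 (toluene, 90 °C) gives (12E)-15,15-(ethylenedioxy)-7α-hydroxylabda-8(17),12-dien-16-al F1. TMSOTf and Et3N convert F1 into the silyl dienol ether (11E)-15,15-(ethylenedioxy)-7α,16-bis(trimethylsilyloxy)labda-8(17),11,13(16)-triene F2. N-Bromosuccinimide in THF at −78 °C brominates the γ-carbon C11 of the s-trans diene and gives the γ-bromo enal (12E)-11-bromo-15,15-(ethylenedioxy)-7α-(trimethylsilyloxy)labda-8(17),12-dien-16-al F3, with C11 still trans to the formyl group. Silver trifluoroacetate and ethereal H2O2 replace the allylic bromide by OOH (silver-assisted perhydrolysis) and give (11S,12E)-15,15-(ethylenedioxy)-11-hydroperoxy-7α-(trimethylsilyloxy)labda-8(17),12-dien-16-al F4; C11 is then set only by the bias of the substrate, and the C11 epimers would be separated at this stage. Aqueous acid as in step 15 turns F4 into 23.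

Step 4 (key step). The enolate may be O-alkylated or alkylated syn to the isopropenyl group; the vinylpalladium species may be reduced by formate before it inserts; or insertion may go 7-endo. The fallback sets out from 5 and comes back at 7, replacing the palladium closure by a cationic one. Alkylation of the enolate of 5 with (Z)-(3-bromoprop-1-en-1-yl)trimethylsilane gives the vinylsilane (5S,6S)-2,6-dimethyl-5-(prop-1-en-2-yl)-6-[(2Z)-3-(trimethylsilyl)prop-2-en-1-yl]cyclohex-2-en-1-one F5, which is isolated. CF3CO2H in CH2Cl2 protonates the isopropenyl group at its CH2 (Markovnikov); the tertiary C4 cation is captured at C3 by the vinylsilane with loss of the silyl group (vinylsilane-terminated cation–olefin cyclization), giving 7.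

Step 7. Hydroboration may occur from the β-face, giving the wrong C9 epimer, or at the ring alkene. The fallback sets out from 8 and comes back at 11, setting C9 under thermodynamic control instead. A Wittig reaction of 8 with Ph3P=CHOMe gives the dienol ether (4aS,8aS)-1-(methoxymethylidene)-2,5,5,8a-tetramethyl-1,4,4a,5,6,7,8,8a-octahydronaphthalene F6; mild acid hydrolysis (α-protonation at C9, the epimerizable aldehyde settling equatorial) gives drim-7-en-11-al F7; NaBH4 reduces F7 to 11.

**Further compounds**
F1 | step 14 | (12E)-15,15-(ethylenedioxy)-7α-hydroxylabda-8(17),12-dien-16-al | C=C1[C@H](O)C[C@H]2C(C)(C)CCC[C@]2(C)[C@H]1C/C=C(/C=O)CC1OCCO1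
F2 | step 14 | (11E)-15,15-(ethylenedioxy)-7α,16-bis(trimethylsilyloxy)labda-8(17),11,13(16)-triene (silyl dienol ether) | C=C1[C@H](O[Si](C)(C)C)C[C@H]2C(C)(C)CCC[C@]2(C)[C@H]1/C=C/C(CC1OCCO1)=CO[Si](C)(C)C
F3 | step 14 | (12E)-11-bromo-15,15-(ethylenedioxy)-7α-(trimethylsilyloxy)labda-8(17),12-dien-16-al (C11 epimers) | C=C1[C@H](O[Si](C)(C)C)C[C@H]2C(C)(C)CCC[C@]2(C)[C@H]1C(Br)/C=C(/C=O)CC1OCCO1
F4 | step 14 | (11S,12E)-15,15-(ethylenedioxy)-11-hydroperoxy-7α-(trimethylsilyloxy)labda-8(17),12-dien-16-al | C=C1[C@H](O[Si](C)(C)C)C[C@H]2C(C)(C)CCC[C@]2(C)[C@H]1[C@@H](OO)/C=C(/C=O)CC1OCCO1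
F5 | step 4 | (5S,6S)-2,6-dimethyl-5-(prop-1-en-2-yl)-6-[(2Z)-3-(trimethylsilyl)prop-2-en-1-yl]cyclohex-2-en-1-one | CC1=CC[C@@H](C(C)=C)[C@](C)(C/C=C\[Si](C)(C)C)C1=O
F6 | step 7 | (4aS,8aS)-1-(methoxymethylidene)-2,5,5,8a-tetramethyl-1,4,4a,5,6,7,8,8a-octahydronaphthalene (E/Z mixture) | CC1=CC[C@H]2C(C)(C)CCC[C@]2(C)C1=COC
F7 | step 7 | drim-7-en-11-al | CC1=CC[C@H]2C(C)(C)CCC[C@]2(C)[C@H]1C=O
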